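**Strategy.** The lactone ring (O1, C2–C6) is cut at the C4–C5 bond. The plan exploits two features of that bond: C5 is bonded to the C6 carbinol carbon, and C4 is one carbon from the acidic C3 position. The bond can therefore be made as a C4=C5 alkene by ring-closing metathesis of an (R)-allylic but-3-enoate, and base then moves the alkene into conjugation (C3=C4) in the same flask. The acyclic precursor gets its C6 oxygen, stereocentre and acyl group at once from a catalytic asymmetric SN2′ esterification of a (Z)-allylic imidate. The all-syn C2′/C4′/C6′ oxygens come from a commercial syn-1,3-diol acetonide aldehyde and one catalyst-controlled allylation.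

Key step: step 9

Remark on the chemistry: the sense of induction is assumed to be (S)-ligand → (S)-carbinol in step 4 and (Rp,S)-catalyst → (R)-allylic ester in step 8; if either runs the other way, the mirror-image ligand or catalyst is used and nothing else changes.

Step 1
Reactants: 1 tert-butyl 2-[(4R,6S)-6-formyl-2,2-dimethyl-1,3-dioxan-4-yl]acetate; 2 tetradecyl(triphenyl)phosphonium bromide
Product: 4 tert-butyl 2-[(4R,6S)-2,2-dimethyl-6-[(1Z)-pentadec-1-en-1-yl]-1,3-dioxan-4-yl]acetate, via phosphonium ylide 3 (not isolated)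
Conditions: 2, NaN(SiMe3)2, THF, 0 °C; then 1, −78 °C to rt
Reagents that add atoms: none
Why: Wittig olefination of the α-alkoxy aldehyde with a non-stabilised ylide at low temperature should attach the C14 chain without epimerising the adjacent ring carbon, and the alkene geometry is irrelevant because it is removed in step 2.

Step 2
Reactants: 4 tert-butyl 2-[(4R,6S)-2,2-dimethyl-6-[(1Z)-pentadec-1-en-1-yl]-1,3-dioxan-4-yl]acetate
Product: 5 tert-butyl 2-[(4R,6R)-2,2-dimethyl-6-pentadecyl-1,3-dioxan-4-yl]acetate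
Conditions: H2 (1 atm), 10% Pd/C, EtOAc, rt
Reagents that add atoms: none
Why: Heterogeneous catalytic hydrogenation of the isolated disubstituted alkene should give the saturated pentadecyl chain while the acetonide and the tert-butyl ester stay intact; no stereocentre is touched.

Step 3
Reactants: 5 tert-butyl 2-[(4R,6R)-2,2-dimethyl-6-pentadecyl-1,3-dioxan-4-yl]acetate
Product: 6 2-[(4S,6R)-2,2-dimethyl-6-pentadecyl-1,3-dioxan-4-yl]ethan-1-ol
Conditions: LiAlH4, THF, 0 °C; Rochelle-salt work-up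
Reagents that add atoms: none
Why: Hydride reduction of the ester to the primary alcohol is a standard transformation that leaves the acetonide and both stereocentres unchanged (the descriptor at C4 changes only through priorities).

Step 4
Reactants: 6 2-[(4S,6R)-2,2-dimethyl-6-pentadecyl-1,3-dioxan-4-yl]ethan-1-ol; 7 allyl acetate
Product: 8 (2S)-1-[(4S,6R)-2,2-dimethyl-6-pentadecyl-1,3-dioxan-4-yl]pent-4-en-2-ol
Conditions: 7 (excess), [Ir(cod)Cl]2 (2.5 mol%), (S)-Cl,MeO-BIPHEP (5 mol%), 4-chloro-3-nitrobenzoic acid (10 mol%), Cs2CO3 (20 mol%), THF, 100 °C, sealed tube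
Reagents that add atoms: none
Why: Krische allylation from the alcohol oxidation level: iridium dehydrogenates the alcohol to the aldehyde, the chiral cyclometalated π-allyliridium benzoate transfers allyl through a closed transition state, and the (S)-ligand should set the new carbinol (S), 1,3-syn to the dioxane oxygen, under catalyst control.

Step 5
Reactants: 8 (2S)-1-[(4S,6R)-2,2-dimethyl-6-pentadecyl-1,3-dioxan-4-yl]pent-4-en-2-ol
Product: 9 tert-butyl{[(2S)-1-[(4R,6R)-2,2-dimethyl-6-pentadecyl-1,3-dioxan-4-yl]pent-4-en-2-yl]oxy}dimethylsilane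
Conditions: TBSCl, imidazole, DMF, rt
Reagents that add atoms: tert-butyldimethylsilyl chloride, CC(C)(C)[Si](C)(C)Cl
Why: Silylation of the only free hydroxyl protects the future C2′ oxygen against imidate formation in step 7 and against oxa-Michael addition in step 9; no stereocentre is affected.

Step 6
Reactants: 9 tert-butyl{[(2S)-1-[(4R,6R)-2,2-dimethyl-6-pentadecyl-1,3-dioxan-4-yl]pent-4-en-2-yl]oxy}dimethylsilane; 10 (2Z)-but-2-ene-1,4-diol
Product: 11 (2Z,5S)-5-[(tert-butyldimethylsilyl)oxy]-6-[(4R,6R)-2,2-dimethyl-6-pentadecyl-1,3-dioxan-4-yl]hex-2-en-1-ol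
Conditions: 10 (3 equiv), Ru(=CH-C6H4-2-OiPr)(SIMes)(S2C6H2Cl2-3,6) (5 mol%), THF, 40 °C
Reagents that add atoms: none
Why: Z-selective cross-metathesis: the dithiolate ligand forces both substituents of the ruthenacyclobutane to one side, so the Z geometry of the diol should be carried into the allylic alcohol, and excess diol suppresses homodimerisation of 9.

Step 7
Reactants: 11 (2Z,5S)-5-[(tert-butyldimethylsilyl)oxy]-6-[(4R,6R)-2,2-dimethyl-6-pentadecyl-1,3-dioxan-4-yl]hex-2-en-1-ol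
Product: 12 (2Z,5S)-5-[(tert-butyldimethylsilyl)oxy]-6-[(4R,6R)-2,2-dimethyl-6-pentadecyl-1,3-dioxan-4-yl]hex-2-en-1-yl 2,2,2-trichloroethanimidate
Conditions: Cl3CCN, DBU (0.1 equiv), CH2Cl2, 0 °C
Reagents that add atoms: trichloroacetonitrile, N#CC(Cl)(Cl)Cl
Why: Base-catalysed addition of the primary allylic alcohol to trichloroacetonitrile (imidate formation) is a standard activation that leaves the Z alkene and all stereocentres unchanged.

Step 8
Reactants: 12 (2Z,5S)-5-[(tert-butyldimethylsilyl)oxy]-6-[(4R,6R)-2,2-dimethyl-6-pentadecyl-1,3-dioxan-4-yl]hex-2-en-1-yl 2,2,2-trichloroethanimidate; 13 but-3-enoic acid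
Product: 14 (3R,5R)-5-[(tert-butyldimethylsilyl)oxy]-6-[(4R,6R)-2,2-dimethyl-6-pentadecyl-1,3-dioxan-4-yl]hex-1-en-3-yl but-3-enoate
Conditions: 13 (3 equiv), [(Rp,S)-COP-OAc]2 = Pd2(μ-OAc)2{(η5-C5H3-[(S)-4-iPr-oxazolin-2-yl])Co(η4-C4Ph4)}2 (1–2 mol%), CH2Cl2, rt
Reagents that add atoms: none
Why: Catalytic asymmetric SN2′ allylic esterification (Overman esterification): the palladacycle, held by the imidate nitrogen, activates the alkene for anti attack of the carboxylic acid at C3, and loss of trichloroacetamide gives the branched ester; the planar-chiral catalyst should fix the alkene face and so the (R) centre (C6 of the lactone), 1,3-syn to the silyloxy group, with the acyl group placed on that oxygen alone.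

Step 9
Reactants: 14 (3R,5R)-5-[(tert-butyldimethylsilyl)oxy]-6-[(4R,6R)-2,2-dimethyl-6-pentadecyl-1,3-dioxan-4-yl]hex-1-en-3-yl but-3-enoate
Product: 16 (6S)-6-{(2R)-2-[(tert-butyldimethylsilyl)oxy]-3-[(4R,6R)-2,2-dimethyl-6-pentadecyl-1,3-dioxan-4-yl]propyl}-5,6-dihydro-2H-pyran-2-one, via 3,6-dihydropyranone 15 (not isolated)
Conditions: second-generation Grubbs catalyst RuCl2(=CHPh)(PCy3)(SIMes) (5 mol%), CH2Cl2 (0.005 M), 40 °C; then DBU (0.3 equiv), rt, same flask
Reagents that add atoms: none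
Why: The ruthenium alkylidene loads onto the unhindered butenoate terminus and a [2+2]/retro-[2+2] sequence with the C6 vinyl group expels ethene and joins C4 to C5 as a cis ring alkene; catalytic DBU then removes the doubly activated C3 proton and the dienolate is reprotonated at C5, so the alkene settles in conjugation as C3=C4 while the C4–C5 bond stays. The closest known reaction type is ring-closing metathesis of allyl but-3-enoates to 3,6-dihydro-2H-pyran-2-ones followed by amine-base conjugation. The one ring closed is the six-membered lactone, formed by olefin metathesis of two terminal alkenes through a ruthenacyclobutane, with the new alkene endocyclic. No stereocentre is created: C6, set in step 8, lies outside both the metathesis and the proton shift, since its C–H is never removed and its C–O bond is not ionised. The step needs ring closure to outrun oligomerisation and alkene migration in the butenoate, which the six-membered ring size, high dilution and short reaction time should secure, and it needs C5 protonation of the dienolate to outrun ring-opening loss of the C6 carboxylate, which the weak amidine base (low dienolate concentration, conjugated lactone as thermodynamic sink) favours. The silyl ether on C2′ keeps that oxygen from adding to the new enoate under the basic conditions.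

Step 10
Reactants: 16 (6S)-6-{(2R)-2-[(tert-butyldimethylsilyl)oxy]-3-[(4R,6R)-2,2-dimethyl-6-pentadecyl-1,3-dioxan-4-yl]propyl}-5,6-dihydro-2H-pyran-2-one
Product: 17 (6S)-6-[(2R,4R,6R)-2,4,6-trihydroxyhenicosyl]-5,6-dihydro-2H-pyran-2-one
Conditions: 48% aq. HF, MeCN, 0 °C to rt
Reagents that add atoms: none
Why: Acidic global deprotection: aqueous HF should hydrolyse the acetonide and cleave the silyl ether in one operation, and the acidic, non-basic medium avoids oxa-Michael closure of the C2′ hydroxyl onto the enoate and leaves all four stereocentres untouched.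

**Compound list**

1 | tert-butyl 2-[(4R,6S)-6-formyl-2,2-dimethyl-1,3-dioxan-4-yl]acetate | O=C[C@@H]1C[C@H](CC(=O)OC(C)(C)C)OC(C)(C)O1 | starting material
2 | tetradecyl(triphenyl)phosphonium bromide | CCCCCCCCCCCCCC[P+](c1ccccc1)(c1ccccc1)c1ccccc1.[Br-] | starting material
3 | tetradecylidene(triphenyl)phosphorane | CCCCCCCCCCCCCC=P(c1ccccc1)(c1ccccc1)c1ccccc1 | intermediate
4 | tert-butyl 2-[(4R,6S)-2,2-dimethyl-6-[(1Z)-pentadec-1-en-1-yl]-1,3-dioxan-4-yl]acetate | CCCCCCCCCCCCC/C=C\[C@@H]1C[C@H](CC(=O)OC(C)(C)C)OC(C)(C)O1 | intermediate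
5 | tert-butyl 2-[(4R,6R)-2,2-dimethyl-6-pentadecyl-1,3-dioxan-4-yl]acetate | CCCCCCCCCCCCCCC[C@@H]1C[C@H](CC(=O)OC(C)(C)C)OC(C)(C)O1 | intermediate
6 | 2-[(4S,6R)-2,2-dimethyl-6-pentadecyl-1,3-dioxan-4-yl]ethan-1-ol | CCCCCCCCCCCCCCC[C@@H]1C[C@H](CCO)OC(C)(C)O1 | intermediate
7 | allyl acetate (prop-2-en-1-yl acetate) | CC(=O)OCC=C | starting material
8 | (2S)-1-[(4S,6R)-2,2-dimethyl-6-pentadecyl-1,3-dioxan-4-yl]pent-4-en-2-ol | CCCCCCCCCCCCCCC[C@@H]1C[C@H](C[C@@H](O)CC=C)OC(C)(C)O1 | intermediate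
9 | tert-butyl{[(2S)-1-[(4R,6R)-2,2-dimethyl-6-pentadecyl-1,3-dioxan-4-yl]pent-4-en-2-yl]oxy}dimethylsilane | CCCCCCCCCCCCCCC[C@@H]1C[C@H](C[C@@H](O[Si](C)(C)C(C)(C)C)CC=C)OC(C)(C)O1 | intermediate
10 | (2Z)-but-2-ene-1,4-diol | OC/C=C\CO | starting material
11 | (2Z,5S)-5-[(tert-butyldimethylsilyl)oxy]-6-[(4R,6R)-2,2-dimethyl-6-pentadecyl-1,3-dioxan-4-yl]hex-2-en-1-ol | CCCCCCCCCCCCCCC[C@@H]1C[C@H](C[C@@H](O[Si](C)(C)C(C)(C)C)C/C=C\CO)OC(C)(C)O1 | intermediate
12 | (2Z,5S)-5-[(tert-butyldimethylsilyl)oxy]-6-[(4R,6R)-2,2-dimethyl-6-pentadecyl-1,3-dioxan-4-yl]hex-2-en-1-yl 2,2,2-trichloroethanimidate | CCCCCCCCCCCCCCC[C@@H]1C[C@H](C[C@@H](O[Si](C)(C)C(C)(C)C)C/C=C\COC(=N)C(Cl)(Cl)Cl)OC(C)(C)O1 | intermediate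
13 | but-3-enoic acid | C=CCC(=O)O | starting material
14 | (3R,5R)-5-[(tert-butyldimethylsilyl)oxy]-6-[(4R,6R)-2,2-dimethyl-6-pentadecyl-1,3-dioxan-4-yl]hex-1-en-3-yl but-3-enoate | CCCCCCCCCCCCCCC[C@@H]1C[C@H](C[C@@H](O[Si](C)(C)C(C)(C)C)C[C@@H](OC(=O)CC=C)C=C)OC(C)(C)O1 | intermediate
15 | (6R)-6-{(2R)-2-[(tert-butyldimethylsilyl)oxy]-3-[(4R,6R)-2,2-dimethyl-6-pentadecyl-1,3-dioxan-4-yl]propyl}-3,6-dihydro-2H-pyran-2-one | CCCCCCCCCCCCCCC[C@@H]1C[C@H](C[C@@H](O[Si](C)(C)C(C)(C)C)C[C@@H]2C=CCC(=O)O2)OC(C)(C)O1 | intermediate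
16 | (6S)-6-{(2R)-2-[(tert-butyldimethylsilyl)oxy]-3-[(4R,6R)-2,2-dimethyl-6-pentadecyl-1,3-dioxan-4-yl]propyl}-5,6-dihydro-2H-pyran-2-one | CCCCCCCCCCCCCCC[C@@H]1C[C@H](C[C@@H](O[Si](C)(C)C(C)(C)C)C[C@@H]2CC=CC(=O)O2)OC(C)(C)O1 | intermediate
17 | (6S)-6-[(2R,4R,6R)-2,4,6-trihydroxyhenicosyl]-5,6-dihydro-2H-pyran-2-one | CCCCCCCCCCCCCCC[C@@H](O)C[C@@H](O)C[C@@H](O)C[C@@H]1CC=CC(=O)O1 | target

**Totals.** Total step count: 10. Longest linear sequence: 10 steps (1 → 17).

**Steps most likely to fail**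

Step 9. In the base stage the dienolate may lose the C6 carboxylate by vinylogous elimination and open the ring to a dienoic acid, or the butenoate alkene may migrate before ring closure. The fallback sets out from 15, which is isolated by stopping step 9 before DBU is added. Hydrogenation (H2, Pd/C, EtOAc) should give the saturated lactone (6S)-6-{(2R)-2-[(tert-butyldimethylsilyl)oxy]-3-[(4R,6R)-2,2-dimethyl-6-pentadecyl-1,3-dioxan-4-yl]propyl}oxan-2-one F1. Enolisation and selenenylation (LiN(iPr)2, THF, −78 °C; PhSeBr) should give the 3-(phenylselanyl) lactone F2 as either C3 epimer. Oxidation (H2O2, pyridine, CH2Cl2, 0 °C) and selenoxide syn-elimination then place the alkene at C3=C4 without any dienolate, and the route is rejoined at 16.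

Step 6. Secondary metathesis may erode the Z geometry, 9 may homodimerise, or the free diol may deactivate the catalyst. The fallback sets out from 9. Ozonolysis (O3, CH2Cl2, −78 °C; PPh3) should give the aldehyde (3R)-3-[(tert-butyldimethylsilyl)oxy]-4-[(4R,6R)-2,2-dimethyl-6-pentadecyl-1,3-dioxan-4-yl]butanal F3. A Z-selective Horner–Wadsworth–Emmons reaction of the Ando type (ethyl 2-(diphenoxyphosphoryl)acetate, NaH, THF, −78 °C) should give ethyl (2Z,5S)-5-[(tert-butyldimethylsilyl)oxy]-6-[(4R,6R)-2,2-dimethyl-6-pentadecyl-1,3-dioxan-4-yl]hex-2-enoate F4. Reduction with iBu2AlH (CH2Cl2, −78 °C) returns to the route at 11.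

Step 8. Facial selectivity may be poor if the catalyst's preference is opposed by the silyloxy centre, and [3,3]-rearrangement of the imidate to the allylic trichloroacetamide may compete. The fallback sets out from 11 and sets C6 by epoxidation instead. Sharpless asymmetric epoxidation (Ti(OiPr)4, L-(+)-diethyl tartrate, tBuOOH, 4 Å sieves, CH2Cl2, −20 °C) should give the epoxy alcohol {(2S,3R)-3-[(2R)-2-[(tert-butyldimethylsilyl)oxy]-3-[(4R,6R)-2,2-dimethyl-6-pentadecyl-1,3-dioxan-4-yl]propyl]oxiran-2-yl}methanol F5. Iodination (I2, PPh3, imidazole, THF) should give the epoxy iodide (2R,3R)-2-(iodomethyl)-3-[(2R)-2-[(tert-butyldimethylsilyl)oxy]-3-[(4R,6R)-2,2-dimethyl-6-pentadecyl-1,3-dioxan-4-yl]propyl]oxirane F6. Reductive opening (Zn, EtOH, reflux) keeps the C3–O bond and should give the allylic alcohol (3R,5S)-5-[(tert-butyldimethylsilyl)oxy]-6-[(4R,6R)-2,2-dimethyl-6-pentadecyl-1,3-dioxan-4-yl]hex-1-en-3-ol F7. Esterification of its single free hydroxyl with 13 (DCC, catalytic DMAP, CH2Cl2, 0 °C) returns to the route at 14.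

**Further compounds**

F1 | step 9 | (6S)-6-{(2R)-2-[(tert-butyldimethylsilyl)oxy]-3-[(4R,6R)-2,2-dimethyl-6-pentadecyl-1,3-dioxan-4-yl]propyl}oxan-2-one | CCCCCCCCCCCCCCC[C@@H]1C[C@H](C[C@@H](O[Si](C)(C)C(C)(C)C)C[C@@H]2CCCC(=O)O2)OC(C)(C)O1
F2 | step 9 | (6S)-6-{(2R)-2-[(tert-butyldimethylsilyl)oxy]-3-[(4R,6R)-2,2-dimethyl-6-pentadecyl-1,3-dioxan-4-yl]propyl}-3-(phenylselanyl)oxan-2-one (either C3 epimer) | CCCCCCCCCCCCCCC[C@@H]1C[C@H](C[C@@H](O[Si](C)(C)C(C)(C)C)C[C@@H]2CCC([Se]c3ccccc3)C(=O)O2)OC(C)(C)O1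
F3 | step 6 | (3R)-3-[(tert-butyldimethylsilyl)oxy]-4-[(4R,6R)-2,2-dimethyl-6-pentadecyl-1,3-dioxan-4-yl]butanal | CCCCCCCCCCCCCCC[C@@H]1C[C@H](C[C@@H](O[Si](C)(C)C(C)(C)C)CC=O)OC(C)(C)O1
F4 | step 6 | ethyl (2Z,5S)-5-[(tert-butyldimethylsilyl)oxy]-6-[(4R,6R)-2,2-dimethyl-6-pentadecyl-1,3-dioxan-4-yl]hex-2-enoate | CCCCCCCCCCCCCCC[C@@H]1C[C@H](C[C@@H](O[Si](C)(C)C(C)(C)C)C/C=C\C(=O)OCC)OC(C)(C)O1
F5 | step 8 | {(2S,3R)-3-[(2R)-2-[(tert-butyldimethylsilyl)oxy]-3-[(4R,6R)-2,2-dimethyl-6-pentadecyl-1,3-dioxan-4-yl]propyl]oxiran-2-yl}methanol | CCCCCCCCCCCCCCC[C@@H]1C[C@H](C[C@@H](O[Si](C)(C)C(C)(C)C)C[C@H]2O[C@H]2CO)OC(C)(C)O1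
F6 | step 8 | (2R,3R)-2-(iodomethyl)-3-[(2R)-2-[(tert-butyldimethylsilyl)oxy]-3-[(4R,6R)-2,2-dimethyl-6-pentadecyl-1,3-dioxan-4-yl]propyl]oxirane | CCCCCCCCCCCCCCC[C@@H]1C[C@H](C[C@@H](O[Si](C)(C)C(C)(C)C)C[C@H]2O[C@H]2CI)OC(C)(C)O1
F7 | step 8 | (3R,5S)-5-[(tert-butyldimethylsilyl)oxy]-6-[(4R,6R)-2,2-dimethyl-6-pentadecyl-1,3-dioxan-4-yl]hex-1-en-3-ol | CCCCCCCCCCCCCCC[C@@H]1C[C@H](C[C@@H](O[Si](C)(C)C(C)(C)C)C[C@@H](O)C=C)OC(C)(C)O1
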